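**Retrosynthetic overview**
- Target 11 comes from the 2-alkoxyisoflavan 8 by reductive removal of the C2 alkoxy group and O-debenzylation. Neither step touches C3.
- 8 comes from one oxa-[4+2] cycloaddition that makes C4–C3 and O1–C2 together, between o-quinone methide 7 and the chiral (E)-β-aryl enol ether 5. Ring C is the only ring formed. Ring B is carried in preformed, and ring A enters as a quinone and is aromatised in the same step.
- Enabling feature: in ring A, O1 (on C8a) and the C6 hydroxyl are para, and C4 sits on C4a, ortho to C8a. Ring A plus C4 is therefore the aromatised form of the o-quinone methide tautomer of commercial 2,3-dimethoxy-5-methyl-1,4-benzoquinone 6, so this half needs no protecting or leaving group.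
- 5 comes from copper-catalysed C–O coupling of (E)-iodoalkene 3 (from aldehyde 1 by benzylation and Takai olefination) with (1S,2R)-2-phenylcyclohexanol 4. The alkoxy group serves as regiochemical director, chiral controller and later leaving group.

Key step: step 4

Assumption: the sense of induction in step 4 is assigned from the s-trans, phenyl-shielded conformer model of trans-2-phenylcyclohexyl enol ethers, by which the (1S,2R)-alcohol combined with the (E)-alkene leads to (3S).

Step 1
Reactants: 1 2-hydroxy-3,4-dimethoxybenzaldehyde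
Product: 2 2-(benzyloxy)-3,4-dimethoxybenzaldehyde
Conditions: BnBr, K2CO3, DMF, 25 °C
Reagents that add atoms: benzyl bromide, BrCc1ccccc1
Why: Williamson ether synthesis on the acidic, aldehyde-chelated phenol should be clean, and the benzyl ether keeps the 2'-oxygen from adding later to the o-quinone methide or the enol ether while staying removable by neutral hydrogenolysis.

Step 2
Reactants: 2 2-(benzyloxy)-3,4-dimethoxybenzaldehyde
Product: 3 2-(benzyloxy)-1-[(E)-2-iodoethenyl]-3,4-dimethoxybenzene
Conditions: CHI3 (2 equiv), CrCl2 (6 equiv), THF, 0 to 25 °C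
Reagents that add atoms: iodoform, IC(I)I
Why: Takai olefination, in which the geminal dichromium reagent formed from CHI3 and CrCl2 adds to the aldehyde and eliminates to the iodoalkene, is reliably (E)-selective for aromatic aldehydes and tolerates aryl ethers.

Step 3
Reactants: 3 2-(benzyloxy)-1-[(E)-2-iodoethenyl]-3,4-dimethoxybenzene, 4 (1S,2R)-2-phenylcyclohexan-1-ol
Product: 5 2-(benzyloxy)-3,4-dimethoxy-1-[(E)-2-{[(1S,2R)-2-phenylcyclohexyl]oxy}ethenyl]benzene
Conditions: CuI (10 mol %), 3,4,7,8-tetramethyl-1,10-phenanthroline (20 mol %), Cs2CO3, toluene, 80 °C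
Reagents that add atoms: none
Why: Ullmann-type copper-catalysed C(sp2)–O coupling of alkenyl iodides with alcohols runs with retention of alkene geometry and touches no bond at the two stereocentres of 4, so (E)-5 should form as a single stereoisomer.

Step 4
Reactants: 5 2-(benzyloxy)-3,4-dimethoxy-1-[(E)-2-{[(1S,2R)-2-phenylcyclohexyl]oxy}ethenyl]benzene, 6 2,3-dimethoxy-5-methyl-1,4-benzoquinone
Product: 8 (2R,3S)-3-[2-(benzyloxy)-3,4-dimethoxyphenyl]-7,8-dimethoxy-2-{[(1S,2R)-2-phenylcyclohexyl]oxy}-3,4-dihydro-2H-chromen-6-ol, via o-quinone methide 7 (not isolated)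
Conditions: Et3N (0.5 equiv), 4 Å MS, toluene, 70 °C, N2, dark; 6 (2 equiv) added to 5 over 12 h by syringe pump
Reagents that add atoms: none
Why: Proposed new method: Et3N reversibly removes a proton from the ring methyl group of 6 (vinylogous to the distal carbonyl), O-protonation of the dienolate gives a low stationary concentration of o-quinone methide 7, and its O=C–C=CH2 unit is captured by the electron-rich alkene of 5 in a concerted but asynchronous inverse-electron-demand oxa-[4+2] cycloaddition in which C4–C3 leads and O1–C2 follows, the aromatisation of ring A making capture irreversible and uncovering the free C6 hydroxyl. The closest known reaction types are the amine-induced tautomerisation of alkyl-1,4-quinones to o-quinone methides with intramolecular or dimerising [4+2] capture, the trapping of chromanol-type o-quinone methides by vinyl ethers, the cycloaddition of o-quinone methides with β-aryl enol ethers to 2-alkoxyisoflavans and the auxiliary-controlled cycloaddition with trans-2-phenylcyclohexyl vinyl ethers; new is the intermolecular capture of a methylbenzoquinone tautomer by a chiral β-aryl enol ether. Ring C is the only ring closed, in an intermolecular [4+2] mode (in the stepwise limit, conjugate addition to the methide carbon followed by 6-exo-trig attack of the phenoxide on the oxocarbenium carbon). C3 is controlled by the auxiliary, because in the s-trans conformer of the enol ether the phenyl ring of the (1S,2R)-2-phenylcyclohexyl group covers one alkene face and the planar heterodiene, which gains no stereocentre of its own so that endo and exo approach to the open face give the same product, bonds to the open face to give (3S); C2 follows from suprafacial addition to the (E)-alkene as (2R), trans to the aryl group, and is erased in step 5. The step needs regioselectivity (the aryl-bearing and not the oxygen-bearing alkene carbon must attack the methide carbon), secured by the alkoxy donor that puts the largest HOMO coefficient on the aryl-bearing carbon and carries the developing charge as an oxocarbenium ion; chemoselectivity for 7 over p-quinone 6, secured by excluding Lewis acid and light, without which enol ethers should not add to methoxyquinones; and capture faster than self-condensation of 6 and 7, secured by slow addition of 6 to 5. Because the auxiliary stays attached, a minor facial isomer is a diastereomer and can be removed by chromatography or crystallisation before C2 is deleted.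

Step 5
Reactants: 8 (2R,3S)-3-[2-(benzyloxy)-3,4-dimethoxyphenyl]-7,8-dimethoxy-2-{[(1S,2R)-2-phenylcyclohexyl]oxy}-3,4-dihydro-2H-chromen-6-ol
Product: 10 (3S)-3-[2-(benzyloxy)-3,4-dimethoxyphenyl]-7,8-dimethoxy-3,4-dihydro-2H-chromen-6-ol, via oxocarbenium ion 9 (not isolated)
Conditions: Et3SiH (5 equiv), TMSOTf (0.2 equiv), CH2Cl2, −78 to −40 °C; then 1 M HCl, THF, 25 °C
Reagents that add atoms: none
Why: Ionic hydrogenation of a cyclic acetal (silane reduction under silyl triflate catalysis): the more basic exocyclic alkoxy oxygen is activated and leaves, the ring oxocarbenium ion 9 keeps the O1–C2 bond and should take hydride at C2 at low temperature faster than it loses H-3, so that C2 becomes CH2, C3 stays (S) and auxiliary 4 is returned after the acidic work-up.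

Step 6
Reactants: 10 (3S)-3-[2-(benzyloxy)-3,4-dimethoxyphenyl]-7,8-dimethoxy-3,4-dihydro-2H-chromen-6-ol
Product: 11 (3S)-3-(2-hydroxy-3,4-dimethoxyphenyl)-7,8-dimethoxy-3,4-dihydro-2H-chromen-6-ol
Conditions: H2 (1 atm), 10% Pd/C, EtOAc–EtOH, 25 °C
Reagents that add atoms: none
Why: Catalytic hydrogenolysis cleaves only the benzylic C–O bond of the aryl benzyl ether, since O1–C2 is not benzylic and no bond at C3 is involved, and so should give 11 with the (3S) centre intact.

**Compound list**
1 | 2-hydroxy-3,4-dimethoxybenzaldehyde | COc1ccc(C=O)c(O)c1OC | starting material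
2 | 2-(benzyloxy)-3,4-dimethoxybenzaldehyde | COc1ccc(C=O)c(OCc2ccccc2)c1OC | intermediate
3 | 2-(benzyloxy)-1-[(E)-2-iodoethenyl]-3,4-dimethoxybenzene | COc1ccc(/C=C/I)c(OCc2ccccc2)c1OC | intermediate
4 | (1S,2R)-2-phenylcyclohexan-1-ol | O[C@H]1CCCC[C@@H]1c1ccccc1 | starting material
5 | 2-(benzyloxy)-3,4-dimethoxy-1-[(E)-2-{[(1S,2R)-2-phenylcyclohexyl]oxy}ethenyl]benzene | COc1ccc(/C=C/O[C@H]2CCCC[C@@H]2c3ccccc3)c(OCc4ccccc4)c1OC | intermediate
6 | 2,3-dimethoxy-5-methyl-1,4-benzoquinone (coenzyme Q0) | COC1=C(OC)C(=O)C(C)=CC1=O | starting material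
7 | 4-hydroxy-2,3-dimethoxy-6-methylidenecyclohexa-2,4-dien-1-one (o-quinone methide tautomer of 6) | C=C1C=C(O)C(OC)=C(OC)C1=O | intermediate
8 | (2R,3S)-3-[2-(benzyloxy)-3,4-dimethoxyphenyl]-7,8-dimethoxy-2-{[(1S,2R)-2-phenylcyclohexyl]oxy}-3,4-dihydro-2H-chromen-6-ol (2,3-trans) | COc1ccc([C@H]2[C@H](O[C@H]3CCCC[C@@H]3c4ccccc4)Oc5c(cc(O)c(OC)c5OC)C2)c(OCc6ccccc6)c1OC | intermediate
9 | (3S)-3-[2-(benzyloxy)-3,4-dimethoxyphenyl]-6-hydroxy-7,8-dimethoxy-3,4-dihydrochromenylium triflate (C2 oxocarbenium ion) | COc1ccc([C@H]2C=[O+]c3c(cc(O)c(OC)c3OC)C2)c(OCc4ccccc4)c1OC.[O-]S(=O)(=O)C(F)(F)F | intermediate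
10 | (3S)-3-[2-(benzyloxy)-3,4-dimethoxyphenyl]-7,8-dimethoxy-3,4-dihydro-2H-chromen-6-ol | COc1ccc([C@H]2COc3c(cc(O)c(OC)c3OC)C2)c(OCc4ccccc4)c1OC | intermediate
11 | (3S)-3-(2-hydroxy-3,4-dimethoxyphenyl)-7,8-dimethoxy-3,4-dihydro-2H-chromen-6-ol | COc1ccc([C@H]2COc3c(cc(O)c(OC)c3OC)C2)c(O)c1OC | target

Total step count: 6. Longest linear sequence: 6 steps (1 to 11). Compounds 4 and 6 enter directly as purchased materials.

**Steps most likely to fail**

**Step 4 (Proposed new method).** Condensation of the dienolate or of 7 with unchanged 6 may outrun the cycloaddition. The temperature that the tautomerisation needs may also erode facial selectivity. The fallback uses known chemistry and generates the same heterodiene by oxidation instead of tautomerisation. It sets out from 6.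
- Reduction with Na2S2O4 (Et2O/H2O) gives 2,3-dimethoxy-5-methylbenzene-1,4-diol F1.
- Benzylation of the less hindered hydroxyl, the one flanked by C–H (BnBr 1 equiv, K2CO3, acetone), gives 4-(benzyloxy)-2,3-dimethoxy-6-methylphenol F2.
- Ag2O in CH2Cl2 at 0 to 25 °C is the established way to turn p-alkoxy-o-methylphenols of the chromanol type into o-quinone methides. It forms 4-(benzyloxy)-2,3-dimethoxy-6-methylidenecyclohexa-2,4-dien-1-one F3 in the flask, which 5 captures as the 6-O-benzyl cycloadduct F4.
- The conditions of step 5 then give the dibenzyl ether F5, and the conditions of step 6 remove both benzyl groups. The route is rejoined at 11.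

**Step 5.** Loss of H-3 from 9 followed by reprotonation would erode enantiopurity. Participation of the 2'-benzyloxy oxygen or endocyclic C2–O1 cleavage would divert material. The fallback sets out from 8 and makes the elimination deliberate.
- Catalytic pyridinium p-toluenesulfonate in refluxing toluene expels 4 and gives the achiral enol ether 3-[2-(benzyloxy)-3,4-dimethoxyphenyl]-7,8-dimethoxy-4H-chromen-6-ol F6, with both bonds of the key step intact.
- Iridium-catalysed asymmetric hydrogenation of this trisubstituted aryl alkene then sets C3 anew. Conditions: [Ir(cod)(L)][B(C6H3(CF3)2)4] with L = tBu-PHOX, ligand antipode chosen for (3S), H2 50 bar, CH2Cl2. This reaction type is known for 4H- and 2H-chromenes. The route is rejoined at 10.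

**Step 3.** Base-induced dehydroiodination of 3 to the arylacetylene and sluggish coupling of the hindered secondary alkoxide may dominate. The fallback builds the C=C bond instead of the C–O bond. It sets out from 4 and 2 and also bypasses step 2.
- Paraformaldehyde and TMSCl (CH2Cl2) convert 4 into chloromethyl (1S,2R)-2-phenylcyclohexyl ether F7.
- PPh3 in toluene gives the phosphonium chloride F8.
- NaHMDS (THF, −78 °C) gives the alkoxymethylidene ylide F9.
- Wittig reaction of F9 with 2 gives 5 together with its (Z)-isomer F10. F10 would lead to the wrong C3 configuration and is removed by chromatography on amine-deactivated silica. The route is rejoined at 5.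

**Further compounds**
F1 | step 4 | 2,3-dimethoxy-5-methylbenzene-1,4-diol | Cc1cc(O)c(OC)c(OC)c1O
F2 | step 4 | 4-(benzyloxy)-2,3-dimethoxy-6-methylphenol | Cc1cc(OCc2ccccc2)c(OC)c(OC)c1O
F3 | step 4 | 4-(benzyloxy)-2,3-dimethoxy-6-methylidenecyclohexa-2,4-dien-1-one | C=C1C=C(OCc2ccccc2)C(OC)=C(OC)C1=O
F4 | step 4 | (2R,3S)-6-(benzyloxy)-3-[2-(benzyloxy)-3,4-dimethoxyphenyl]-7,8-dimethoxy-2-{[(1S,2R)-2-phenylcyclohexyl]oxy}-3,4-dihydro-2H-chromene | COc1ccc([C@H]2[C@H](O[C@H]3CCCC[C@@H]3c4ccccc4)Oc5c(cc(OCc7ccccc7)c(OC)c5OC)C2)c(OCc6ccccc6)c1OC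
F5 | step 4 | (3S)-6-(benzyloxy)-3-[2-(benzyloxy)-3,4-dimethoxyphenyl]-7,8-dimethoxy-3,4-dihydro-2H-chromene | COc1ccc([C@H]2COc3c(cc(OCc5ccccc5)c(OC)c3OC)C2)c(OCc4ccccc4)c1OC
F6 | step 5 | 3-[2-(benzyloxy)-3,4-dimethoxyphenyl]-7,8-dimethoxy-4H-chromen-6-ol | COc1ccc(C2=COc3c(cc(O)c(OC)c3OC)C2)c(OCc4ccccc4)c1OC
F7 | step 3 | chloromethyl (1S,2R)-2-phenylcyclohexyl ether | ClCO[C@H]1CCCC[C@@H]1c1ccccc1
F8 | step 3 | triphenyl({[(1S,2R)-2-phenylcyclohexyl]oxy}methyl)phosphonium chloride | [Cl-].C(O[C@H]1CCCC[C@@H]1c1ccccc1)[P+](c1ccccc1)(c1ccccc1)c1ccccc1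
F9 | step 3 | triphenyl({[(1S,2R)-2-phenylcyclohexyl]oxy}methylidene)phosphorane | C(=P(c1ccccc1)(c1ccccc1)c1ccccc1)O[C@H]1CCCC[C@@H]1c1ccccc1
F10 | step 3 | 2-(benzyloxy)-3,4-dimethoxy-1-[(Z)-2-{[(1S,2R)-2-phenylcyclohexyl]oxy}ethenyl]benzene | COc1ccc(/C=C\O[C@H]2CCCC[C@@H]2c3ccccc3)c(OCc4ccccc4)c1OC
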